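**Retrosynthetic overview**

1. The target is the exo,exo 2,6-diaryl-3,7-dioxabicyclo[3.3.0]octane. In furo[3,4-c]furan numbering, ring A is C1(guaiacyl)–O2–C3–C3a–C6a and ring B is C3a–C4(3-hydroxy-4,5-dimethoxyphenyl)–O5–C6–C6a. The last step only removes two aryl TIPS ethers.
2. Key disconnection: both rings, the C3a–C6a and C4–O5 bonds and the stereocentres C3a, C4 and C6a come in one pot from an open-chain epoxy cinnamyl ether. Cp2TiCl opens the oxirane (O5, C6, C6a) at C6a, the radical closes ring A onto the alkene, and iodine then lets O5 bond to benzylic C4. Ring B is thus the oxirane enlarged from three to five atoms by insertion of the alkene carbons C3a and C4 into its C6a–O5 bond.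
3. Enabling feature: oxirane carbon C6a and alkene carbon C3a are 1,5-related through the C1–O2–C3 ether tether (a 3-oxa-5-hexenyl radical), and C4 bears the para-methoxy aryl ring that stabilises the benzylic radical and cation to which O5 returns. C1 is the only stereocentre made beforehand, because the oxirane centre is erased at the radical stage.
4. The precursor is a Williamson union of an epoxy alcohol (vanillin: TIPS ether, vinyl Grignard, Sharpless kinetic resolution to set C1) with a cinnamyl bromide (3-hydroxy-4,5-dimethoxybenzaldehyde: TIPS ether, HWE, DIBAL-H, Appel).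
5. Ring order: oxirane (step 3), then ring A and ring B, in this order, within step 9.

Key step: step 9

Remark: the SMILES is read as the exo,exo (pinoresinol-type) isomer (1S,3aR,4S,6aR); 3-hydroxy-4,5-dimethoxybenzaldehyde and D-(−)-diisopropyl tartrate are taken as commercial.

**Route**

Step 1
Reactants: 1 vanillin (4-hydroxy-3-methoxybenzaldehyde)
Product: 2 3-methoxy-4-(triisopropylsilyloxy)benzaldehyde
Conditions: TIPSCl, imidazole, DMF, rt
Reagents that add atoms: triisopropylsilyl chloride, CC(C)[Si](Cl)(C(C)C)C(C)C
Why: Imidazole-promoted silyl ether formation masks the phenol for the Grignard, alkoxide and trivalent-titanium steps, and the hindered aryl TIPS ether should resist these and fall only to fluoride at the end.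

Step 2
Reactants: 2 3-methoxy-4-(triisopropylsilyloxy)benzaldehyde
Product: 3 rac-1-[3-methoxy-4-(triisopropylsilyloxy)phenyl]prop-2-en-1-ol
Conditions: CH2=CHMgBr, THF, −78 → 0 °C; then H2O
Reagents that add atoms: vinylmagnesium bromide, C=C[Mg]Br
Why: Grignard 1,2-addition to the aldehyde should give the secondary allylic alcohol as the racemate, whose carbinol centre is resolved in step 3.

Step 3
Reactants: 3 rac-1-[3-methoxy-4-(triisopropylsilyloxy)phenyl]prop-2-en-1-ol
Product: 4 (R)-[3-methoxy-4-(triisopropylsilyloxy)phenyl][(S)-oxiran-2-yl]methanol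
Conditions: Ti(OiPr)4, D-(−)-DIPT, t-BuOOH (0.55 equiv), 4 Å MS, CH2Cl2, −20 °C, stopped near half conversion
Reagents that add atoms: tert-butyl hydroperoxide, CC(C)(C)OO
Why: In this Sharpless kinetic resolution (titanium–tartrate epoxidation of a secondary allylic alcohol) the D-(−)-DIPT catalyst should epoxidise the (S)-alcohol much faster than the (R)-alcohol and on the alkene face that gives the erythro epoxy alcohol, so the carbinol centre that becomes C1 is selected and the oxirane centre is set by the catalyst.

Step 4
Reactants: 5 3-hydroxy-4,5-dimethoxybenzaldehyde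
Product: 6 3,4-dimethoxy-5-(triisopropylsilyloxy)benzaldehyde
Conditions: TIPSCl, imidazole, DMF, rt
Reagents that add atoms: triisopropylsilyl chloride, CC(C)[Si](Cl)(C(C)C)C(C)C
Why: The same imidazole-promoted silyl ether formation protects the second phenol with a group that leaves in the same final operation.

Step 5
Reactants: 6 3,4-dimethoxy-5-(triisopropylsilyloxy)benzaldehyde
Product: 7 ethyl (E)-3-[3,4-dimethoxy-5-(triisopropylsilyloxy)phenyl]prop-2-enoate
Conditions: (EtO)2P(O)CH2CO2Et, NaH, THF, 0 °C → rt
Reagents that add atoms: triethyl phosphonoacetate, CCOC(=O)CP(=O)(OCC)OCC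
Why: Horner–Wadsworth–Emmons olefination with the stabilised phosphonate anion should give the (E)-cinnamate.

Step 6
Reactants: 7 ethyl (E)-3-[3,4-dimethoxy-5-(triisopropylsilyloxy)phenyl]prop-2-enoate
Product: 8 (E)-3-[3,4-dimethoxy-5-(triisopropylsilyloxy)phenyl]prop-2-en-1-ol
Conditions: i-Bu2AlH (2.2 equiv), CH2Cl2, −78 °C; aq. potassium sodium tartrate
Reagents that add atoms: none
Why: DIBAL-H 1,2-reduction of the unsaturated ester at low temperature should give the allylic alcohol without touching the alkene or the silyl ether.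

Step 7
Reactants: 8 (E)-3-[3,4-dimethoxy-5-(triisopropylsilyloxy)phenyl]prop-2-en-1-ol
Product: 9 {5-[(E)-3-bromoprop-1-en-1-yl]-2,3-dimethoxyphenoxy}triisopropylsilane
Conditions: CBr4, PPh3, CH2Cl2, 0 °C; used at once
Reagents that add atoms: carbon tetrabromide, BrC(Br)(Br)Br
Why: The Appel reaction (SN2 displacement on the alkoxyphosphonium salt at the primary allylic carbon) should give the cinnamyl bromide under neutral conditions that suit this easily ionised, electron-rich halide.

Step 8
Reactants: 4 (R)-[3-methoxy-4-(triisopropylsilyloxy)phenyl][(S)-oxiran-2-yl]methanol, 9 {5-[(E)-3-bromoprop-1-en-1-yl]-2,3-dimethoxyphenoxy}triisopropylsilane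
Product: 10 (S)-2-[(R)-{[(E)-3-[3,4-dimethoxy-5-(triisopropylsilyloxy)phenyl]prop-2-en-1-yl]oxy}[3-methoxy-4-(triisopropylsilyloxy)phenyl]methyl]oxirane
Conditions: NaH (added last), n-Bu4NI (cat.), THF, 0 °C → rt
Reagents that add atoms: none
Why: In this Williamson ether synthesis the sodium alkoxide of 4 should displace the primary allylic bromide by SN2 without touching a stereocentre, and THF at 0 °C with the bromide already present keeps alkylation ahead of Payne rearrangement and avoids the cleavage of aryl silyl ethers that NaH causes in DMF.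

Step 9
Reactants: 10 (S)-2-[(R)-{[(E)-3-[3,4-dimethoxy-5-(triisopropylsilyloxy)phenyl]prop-2-en-1-yl]oxy}[3-methoxy-4-(triisopropylsilyloxy)phenyl]methyl]oxirane
Product: 13 (1S,3aR,4S,6aR)-4-[3,4-dimethoxy-5-(triisopropylsilyloxy)phenyl]-1-[3-methoxy-4-(triisopropylsilyloxy)phenyl]tetrahydro-1H,3H-furo[3,4-c]furan, via bis-titanated tetrahydrofuran 11 (not isolated), via benzylic iodide 12 (not isolated)
Conditions: Cp2TiCl (2.5 equiv, preformed from Cp2TiCl2 [(C5H5)2TiCl2] and Zn dust in THF) added slowly to 10, THF, rt; then I2 (1.5 equiv), rt → 50 °C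
Reagents that add atoms: none
Why: Cp2TiCl (trivalent titanium) transfers one electron to the oxirane of 10 and breaks its C6a–O5 bond to give a secondary β-titanoxy radical at C6a, which adds to the cinnamyl alkene (new C6a–C3a bond) and leaves a benzylic radical at C4 that a second Cp2TiCl traps as 11; iodine turns the C4–Ti bond into the benzylic iodide 12, and loss of iodide from this para-methoxybenzylic position lets the titanium-bound O5 close the C4–O5 bond, so that ring B consists of the three oxirane atoms O5, C6 and C6a with C3a and C4 inserted into the former oxirane C–O bond. The closest known reaction type is the titanocene chloride-mediated reductive epoxide opening with radical cyclisation (Nugent–RajanBabu reaction) followed by iodine-induced etherification of the benzylic titanium species, which is precedented for epoxy cinnamyl ethers of exactly this kind. Ring A closes by a 5-exo-trig radical cyclisation of a 3-oxa-5-hexenyl radical and ring B by a 5-exo-tet attack of the alkoxide oxygen on the benzylic iodide or the cation derived from it. C6a and C3a are controlled by the C1 stereocentre through a chair-like Beckwith–Houk transition state with the C1 aryl group pseudo-equatorial, which places the titanoxymethyl group trans to that aryl group and cis to the new benzylic carbon. C4 is controlled by the cis-fused bicycle being formed, because the planar benzylic carbon is attacked so that its aryl group ends up exo on the convex face, the lower-energy arrangement. The step needs oxirane opening at the internal carbon, 5-exo instead of 6-endo addition and cyclisation faster than reduction of the first radical; the more substituted radical, the aryl group on the alkene terminus (benzylic adduct radical) and slow addition of Cp2TiCl secure these, and since the oxirane stereocentre is lost at the radical stage either epoxide epimer should give 13.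

Step 10
Reactants: 13 (1S,3aR,4S,6aR)-4-[3,4-dimethoxy-5-(triisopropylsilyloxy)phenyl]-1-[3-methoxy-4-(triisopropylsilyloxy)phenyl]tetrahydro-1H,3H-furo[3,4-c]furan
Product: 14 4-[(1S,3aR,4S,6aR)-4-(3-hydroxy-4,5-dimethoxyphenyl)tetrahydro-1H,3H-furo[3,4-c]furan-1-yl]-2-methoxyphenol (CNP0324902.1)
Conditions: Bu4NF, AcOH, THF, 0 °C → rt
Reagents that add atoms: none
Why: Fluoride-mediated desilylation should cleave both aryl TIPS ethers, and the acetic acid buffer protonates the phenoxides at once so that the benzylic ether stereocentres see neither strong base nor acid.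

**Compound list**

1 | vanillin (4-hydroxy-3-methoxybenzaldehyde) | COc1cc(C=O)ccc1O | starting material
2 | 3-methoxy-4-(triisopropylsilyloxy)benzaldehyde | COc1cc(C=O)ccc1O[Si](C(C)C)(C(C)C)C(C)C | intermediate
3 | rac-1-[3-methoxy-4-(triisopropylsilyloxy)phenyl]prop-2-en-1-ol | COc1cc(C(O)C=C)ccc1O[Si](C(C)C)(C(C)C)C(C)C | intermediate
4 | (R)-[3-methoxy-4-(triisopropylsilyloxy)phenyl][(S)-oxiran-2-yl]methanol (erythro epoxy alcohol) | COc1cc([C@H]([C@@H]2CO2)O)ccc1O[Si](C(C)C)(C(C)C)C(C)C | intermediate
5 | 3-hydroxy-4,5-dimethoxybenzaldehyde | COc1cc(C=O)cc(O)c1OC | starting material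
6 | 3,4-dimethoxy-5-(triisopropylsilyloxy)benzaldehyde | COc1cc(C=O)cc(O[Si](C(C)C)(C(C)C)C(C)C)c1OC | intermediate
7 | ethyl (E)-3-[3,4-dimethoxy-5-(triisopropylsilyloxy)phenyl]prop-2-enoate | CCOC(=O)/C=C/c1cc(OC)c(OC)c(O[Si](C(C)C)(C(C)C)C(C)C)c1 | intermediate
8 | (E)-3-[3,4-dimethoxy-5-(triisopropylsilyloxy)phenyl]prop-2-en-1-ol | OC/C=C/c1cc(OC)c(OC)c(O[Si](C(C)C)(C(C)C)C(C)C)c1 | intermediate
9 | {5-[(E)-3-bromoprop-1-en-1-yl]-2,3-dimethoxyphenoxy}triisopropylsilane | BrC/C=C/c1cc(OC)c(OC)c(O[Si](C(C)C)(C(C)C)C(C)C)c1 | intermediate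
10 | (S)-2-[(R)-{[(E)-3-[3,4-dimethoxy-5-(triisopropylsilyloxy)phenyl]prop-2-en-1-yl]oxy}[3-methoxy-4-(triisopropylsilyloxy)phenyl]methyl]oxirane | COc1cc([C@H]([C@@H]2CO2)OC/C=C/c2cc(O[Si](C(C)C)(C(C)C)C(C)C)c(OC)c(OC)c2)ccc1O[Si](C(C)C)(C(C)C)C(C)C | intermediate
11 | bis-titanated tetrahydrofuran: (2S,3R,4R)-2-[3-methoxy-4-(triisopropylsilyloxy)phenyl]tetrahydrofuran carrying CH2–O–TiCp2Cl on C3 and CH(aryl)–TiCp2Cl on C4 (aryl = 3,4-dimethoxy-5-(triisopropylsilyloxy)phenyl; benzylic carbon of undefined configuration; Cp rings written σ-bonded in the SMILES) | COc1cc([C@H]2OC[C@H](C([Ti](Cl)(C3C=CC=C3)C3C=CC=C3)c3cc(O[Si](C(C)C)(C(C)C)C(C)C)c(OC)c(OC)c3)[C@@H]2CO[Ti](Cl)(C2C=CC=C2)C2C=CC=C2)ccc1O[Si](C(C)C)(C(C)C)C(C)C | intermediate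
12 | benzylic iodide: as 11 but with CH(aryl)–I on C4 (benzylic carbon of undefined configuration), still the Cp2TiCl alkoxide on the C3 CH2O group | COc1cc([C@H]2OC[C@H](C(I)c3cc(O[Si](C(C)C)(C(C)C)C(C)C)c(OC)c(OC)c3)[C@@H]2CO[Ti](Cl)(C2C=CC=C2)C2C=CC=C2)ccc1O[Si](C(C)C)(C(C)C)C(C)C | intermediate
13 | (1S,3aR,4S,6aR)-4-[3,4-dimethoxy-5-(triisopropylsilyloxy)phenyl]-1-[3-methoxy-4-(triisopropylsilyloxy)phenyl]tetrahydro-1H,3H-furo[3,4-c]furan | COc1cc([C@H]2OC[C@H]3[C@@H]2CO[C@@H]3c2cc(O[Si](C(C)C)(C(C)C)C(C)C)c(OC)c(OC)c2)ccc1O[Si](C(C)C)(C(C)C)C(C)C | intermediate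
14 | 4-[(1S,3aR,4S,6aR)-4-(3-hydroxy-4,5-dimethoxyphenyl)tetrahydro-1H,3H-furo[3,4-c]furan-1-yl]-2-methoxyphenol | COc1cc([C@H]2OC[C@H]3[C@@H]2CO[C@@H]3c2cc(O)c(OC)c(OC)c2)ccc1O | target

**Step count and risks**

Total step count: 10. Longest linear sequence: 7 steps (steps 4 to 10, from 5 to 14).

Steps most likely to fail:

Step 9. The benzylic titanium species may be protonated, or the benzylic iodide may lose HI, before O5 can attack; reduction of the first radical by Cp2TiCl may also compete with cyclisation, so that ring B does not close in the same pot. The fallback sets out from 10 and comes back at 13. The titanocene cyclisation is run with an acidic aqueous quench instead of iodine, the well-precedented way to the reduced product, [(2S,3R,4R)-4-[3,4-dimethoxy-5-(triisopropylsilyloxy)benzyl]-2-[3-methoxy-4-(triisopropylsilyloxy)phenyl]tetrahydrofuran-3-yl]methanol F1. Ring B is then closed by DDQ in CH2Cl2 over 4 Å MS at 0 °C, a known benzylic oxidative cycloetherification. DDQ should abstract hydride from the benzylic CH2 of the more electron-rich trioxygenated ring, and the primary alcohol should capture the para-methoxybenzylic cation to give 13.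

Step 3. Rate discrimination between the enantiomers may be poor for a terminal vinyl carbinol, and the electron-rich benzylic epoxy alcohol may ionise or rearrange on the titanium alkoxide. The fallback sets out from 3 and comes back at 4, with the epimeric part rejoining at 13. A lipase-catalysed acylative resolution (Burkholderia cepacia lipase or CAL-B, vinyl acetate) should, by the usual selectivity for secondary alcohols, acylate the (R)-alcohol and leave (S)-1-[3-methoxy-4-(triisopropylsilyloxy)phenyl]prop-2-en-1-ol F2. Hydroxyl-directed epoxidation of F2 with mCPBA and NaHCO3 in CH2Cl2 should give 4 together with its oxirane epimer, (R)-[3-methoxy-4-(triisopropylsilyloxy)phenyl][(R)-oxiran-2-yl]methanol F3. The mixture is taken through step 8, where F3 gives the epimeric ether (R)-2-[(R)-{[(E)-3-[3,4-dimethoxy-5-(triisopropylsilyloxy)phenyl]prop-2-en-1-yl]oxy}[3-methoxy-4-(triisopropylsilyloxy)phenyl]methyl]oxirane F4. Both ethers should converge on 13 in step 9 because the oxirane stereocentre is erased there.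

Step 8. The epoxy alkoxide may undergo Payne rearrangement before it is alkylated, and the labile electron-rich cinnamyl bromide may ionise or hydrolyse. The fallback sets out from 8 (and 4), bypasses 9 and comes back at 10. Alcohol 8 is converted with ClCO2Me and pyridine into (E)-3-[3,4-dimethoxy-5-(triisopropylsilyloxy)phenyl]prop-2-en-1-yl methyl carbonate F5. Alcohol 4 is then O-allylated with F5 by Pd(PPh3)4 (zerovalent palladium) in THF, a Tsuji–Trost allylic etherification under neutral conditions. Only a catalytic amount of alkoxide is present at any time, and attack on the π-allyl complex at its unhindered terminus should give the linear (E) ether 10.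

**Further compounds**

F1 | step 9 | [(2S,3R,4R)-4-[3,4-dimethoxy-5-(triisopropylsilyloxy)benzyl]-2-[3-methoxy-4-(triisopropylsilyloxy)phenyl]tetrahydrofuran-3-yl]methanol | COc1cc([C@H]2OC[C@H](Cc3cc(O[Si](C(C)C)(C(C)C)C(C)C)c(OC)c(OC)c3)[C@@H]2CO)ccc1O[Si](C(C)C)(C(C)C)C(C)C
F2 | step 3 | (S)-1-[3-methoxy-4-(triisopropylsilyloxy)phenyl]prop-2-en-1-ol | COc1cc([C@H](C=C)O)ccc1O[Si](C(C)C)(C(C)C)C(C)C
F3 | step 3 | (R)-[3-methoxy-4-(triisopropylsilyloxy)phenyl][(R)-oxiran-2-yl]methanol | COc1cc([C@H]([C@H]2CO2)O)ccc1O[Si](C(C)C)(C(C)C)C(C)C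
F4 | step 3 | (R)-2-[(R)-{[(E)-3-[3,4-dimethoxy-5-(triisopropylsilyloxy)phenyl]prop-2-en-1-yl]oxy}[3-methoxy-4-(triisopropylsilyloxy)phenyl]methyl]oxirane | COc1cc([C@H]([C@H]2CO2)OC/C=C/c2cc(O[Si](C(C)C)(C(C)C)C(C)C)c(OC)c(OC)c2)ccc1O[Si](C(C)C)(C(C)C)C(C)C
F5 | step 8 | (E)-3-[3,4-dimethoxy-5-(triisopropylsilyloxy)phenyl]prop-2-en-1-yl methyl carbonate | COC(=O)OC/C=C/c1cc(OC)c(OC)c(O[Si](C(C)C)(C(C)C)C(C)C)c1
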